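**Strategy**

The route rests on cutting ring A away from the rest of the flavone at two neighbouring atoms: O1 is bonded to C8a and the C4 carbonyl carbon to C4a, an ortho oxygen/acyl pair that an aryne can take up from a carboxylic acid. A fluoride-released 3,5-bis(benzyloxy)-4-methoxybenzyne therefore inserts into the O–C(acyl) bond of a (Z)-α-methoxycinnamic acid carrying ring B, C2, C3 and C4, forming C8a–O1 and C4a–C4 in one operation and giving the open 2'-hydroxychalcone. The aryne precursor is an o-silylaryl triflate with benzyloxy beside silicon and hydrogen beside the triflate. Iodine/DMSO ring closure, debenzylation, C8 bromination and copper-catalysed methoxylation finish the target.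

Key step: step 8

Assumption: the aldehyde-to-phenol conversion (step 4) is run as a Baeyer–Villiger oxidation with formate methanolysis, because the aldehyde carries no free ortho or para hydroxyl for a Dakin oxidation proper.

**Route**

Step 1
Reactants: 1 methyl 3,5-dihydroxy-4-methoxybenzoate
Product: 2 methyl 3,5-bis(benzyloxy)-4-methoxybenzoate
Conditions: BnBr (2.4 equiv), K2CO3, DMF, 60 °C
Reagents that add atoms: benzyl bromide, BrCc1ccccc1
Why: Williamson O-alkylation of both phenols under carbonate base is routine for gallate esters and leaves the ester and the methyl ether untouched.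

Step 2
Reactants: 2 methyl 3,5-bis(benzyloxy)-4-methoxybenzoate
Product: 3 [3,5-bis(benzyloxy)-4-methoxyphenyl]methanol
Conditions: LiAlH4, THF, 0 °C
Reagents that add atoms: none
Why: Hydride reduction of the aromatic ester with LiAlH4 should give the benzylic alcohol without affecting the aryl benzyl and methyl ethers.

Step 3
Reactants: 3 [3,5-bis(benzyloxy)-4-methoxyphenyl]methanol
Product: 4 3,5-bis(benzyloxy)-4-methoxybenzaldehyde
Conditions: activated MnO2 (excess), CH2Cl2, rt
Reagents that add atoms: none
Why: Activated MnO2 oxidises benzylic alcohols selectively to aldehydes and cannot over-oxidise to the acid.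

Step 4
Reactants: 4 3,5-bis(benzyloxy)-4-methoxybenzaldehyde
Product: 6 3,5-bis(benzyloxy)-4-methoxyphenol, via aryl formate 5 (not isolated)
Conditions: mCPBA, CH2Cl2, rt; then K2CO3 (cat.), MeOH, rt
Reagents that add atoms: mCPBA, OOC(=O)c1cccc(Cl)c1
Why: In this Baeyer–Villiger oxidation the electron-rich para-methoxyaryl group migrates in preference to hydride, giving the aryl formate, which mild methanolysis cleaves to the phenol (a Dakin-type overall change).

Step 5
Reactants: 6 3,5-bis(benzyloxy)-4-methoxyphenol
Product: 7 3,5-bis(benzyloxy)-2-bromo-4-methoxyphenol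
Conditions: NBS (1.0 equiv), CH2Cl2, −78 to 0 °C
Reagents that add atoms: N-bromosuccinimide, BrN1C(=O)CCC1=O
Why: Electrophilic aromatic bromination is directed ortho by the phenol; the para position is blocked and the two ortho positions are equivalent by symmetry, so one equivalent of NBS in the cold should give a single monobromide.

Step 6
Reactants: 7 3,5-bis(benzyloxy)-2-bromo-4-methoxyphenol
Product: 10 3,5-bis(benzyloxy)-4-methoxy-2-(trimethylsilyl)phenyl trifluoromethanesulfonate, via aryl trimethylsilyl ether 8 (not isolated), via lithium 2-silylphenoxide 9 (not isolated)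
Conditions: HMDS, THF, 65 °C, then volatiles removed; n-BuLi, THF, −78 °C; Tf2O, −78 °C to rt
Reagents that add atoms: hexamethyldisilazane, C[Si](C)(C)N[Si](C)(C)C; triflic anhydride, FC(F)(F)S(=O)(=O)OS(=O)(=O)C(F)(F)F
Why: O-silylation, bromine–lithium exchange, retro-Brook 1,3-shift of silicon from oxygen to carbon and O-triflation of the released phenoxide form the standard sequence to o-silylaryl triflates, and the benzyl ethers are inert to n-BuLi at −78 °C.

Step 7
Reactants: 11 2,4,5-trimethoxybenzaldehyde; 12 methyl methoxyacetate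
Product: 14 (Z)-2-methoxy-3-(2,4,5-trimethoxyphenyl)acrylic acid, via methyl ester 13 (not isolated)
Conditions: NaOMe (3 equiv), 12 (3 equiv), MeOH, reflux; then 2 M aq. NaOH, reflux; aq. HCl
Reagents that add atoms: sodium hydroxide, [Na+].[OH-]
Why: Claisen-type aldol condensation of the ester enolate with the non-enolisable aldehyde and E1cB dehydration should give the thermodynamically preferred (Z)-alkene (aryl trans to the carboxyl), and saponification in the same pot frees the acid.

Step 8
Reactants: 10 3,5-bis(benzyloxy)-4-methoxy-2-(trimethylsilyl)phenyl trifluoromethanesulfonate; 14 (Z)-2-methoxy-3-(2,4,5-trimethoxyphenyl)acrylic acid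
Product: 16 (Z)-1-[2,4-bis(benzyloxy)-6-hydroxy-3-methoxyphenyl]-2-methoxy-3-(2,4,5-trimethoxyphenyl)prop-2-en-1-one, via aryne 15 (not isolated)
Conditions: 10 (1 equiv), 14 (1.5 equiv), CsF (4 equiv), THF, 125 °C, sealed tube
Reagents that add atoms: none
Why: Fluoride attacks silicon of 10 and triflate departs to give aryne 15; the cesium carboxylate of 14 adds through oxygen to the aryne carbon that bore the triflate, the aryl anion formed beside the benzyloxy group attacks the neighbouring ester carbonyl to give a four-membered alkoxide, and this opens to the o-acylphenoxide, which is protonated to 16. The closest known reaction type is the fluoride-induced formal insertion of arynes into the C–O bond of carboxylic acids, which delivers o-hydroxyaryl ketones. No ring remains in the product (the transient four-membered ring reopens) and no stereocentre is made; the (Z)-alkene of 14 is a spectator and should be carried over unchanged. The step needs regioselective addition to the unsymmetrical aryne, and this is secured by having a benzyloxy group on only one flank: its inductive pull distorts the triple bond so that the oxygen nucleophile enters at the distal carbon (future C8a) and the anion develops at the proximal one (future C4a). It also needs acyl transfer to outrun protonation of the aryl anion, which hot aprotic THF and the carboxylate form of the acid favour, while the α-methoxy and electron-rich β-aryl groups make the enone a poor oxa-Michael acceptor, so the chalcone should stay open.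

Step 9
Reactants: 16 (Z)-1-[2,4-bis(benzyloxy)-6-hydroxy-3-methoxyphenyl]-2-methoxy-3-(2,4,5-trimethoxyphenyl)prop-2-en-1-one
Product: 17 5,7-bis(benzyloxy)-3,6-dimethoxy-2-(2,4,5-trimethoxyphenyl)-4H-chromen-4-one
Conditions: I2 (0.1 equiv), DMSO, 120 °C
Reagents that add atoms: none
Why: In this iodine/DMSO oxidative cyclisation of a 2'-hydroxychalcone the phenol oxygen attacks the iodine-activated, electron-rich alkene at the benzylic carbon in a 6-endo sense and loss of HI gives the chromone, DMSO reoxidising HI to I2; the alkene geometry is lost without consequence.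

Step 10
Reactants: 17 5,7-bis(benzyloxy)-3,6-dimethoxy-2-(2,4,5-trimethoxyphenyl)-4H-chromen-4-one
Product: 18 5,7-dihydroxy-3,6-dimethoxy-2-(2,4,5-trimethoxyphenyl)-4H-chromen-4-one
Conditions: H2 (1 atm), 10% Pd/C, EtOAc–MeOH, rt
Reagents that add atoms: none
Why: Catalytic hydrogenolysis cleaves both aryl benzyl ethers, while the tetrasubstituted, vinylogous-ester C2=C3 bond of the chromone should resist reduction under these mild conditions.

Step 11
Reactants: 18 5,7-dihydroxy-3,6-dimethoxy-2-(2,4,5-trimethoxyphenyl)-4H-chromen-4-one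
Product: 19 8-bromo-5,7-dihydroxy-3,6-dimethoxy-2-(2,4,5-trimethoxyphenyl)-4H-chromen-4-one
Conditions: NBS (1.0 equiv), DMF, 0 °C
Reagents that add atoms: N-bromosuccinimide, BrN1C(=O)CCC1=O
Why: In this electrophilic aromatic bromination C8 is the only free position of ring A and lies ortho to the 7-hydroxyl and para to the 5-hydroxyl, so it should react well ahead of the ring B carbons, which sit on an aryl group attached to the electron-poor chromone.

Step 12
Reactants: 19 8-bromo-5,7-dihydroxy-3,6-dimethoxy-2-(2,4,5-trimethoxyphenyl)-4H-chromen-4-one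
Product: 20 5,7-dihydroxy-3,6,8-trimethoxy-2-(2,4,5-trimethoxyphenyl)-4H-chromen-4-one (5,7-dihydroxy-3,6,8,2',4',5'-hexamethoxyflavone)
Conditions: NaOMe (10 equiv), CuBr (0.2 equiv), MeOH–DMF, 110 °C; aq. HCl work-up
Reagents that add atoms: sodium methoxide, [Na+].[O-]C
Why: Copper-catalysed Ullmann-type methoxylation of aryl bromides with NaOMe is established for unprotected ortho-bromophenols, and the bis-phenoxide form of the chromone is deactivated towards attack by methoxide at C2.

**Compound list**

1 | methyl 3,5-dihydroxy-4-methoxybenzoate | COC(=O)c1cc(O)c(OC)c(O)c1 | starting material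
2 | methyl 3,5-bis(benzyloxy)-4-methoxybenzoate | COC(=O)c1cc(OCc2ccccc2)c(OC)c(OCc2ccccc2)c1 | intermediate
3 | [3,5-bis(benzyloxy)-4-methoxyphenyl]methanol | OCc1cc(OCc2ccccc2)c(OC)c(OCc2ccccc2)c1 | intermediate
4 | 3,5-bis(benzyloxy)-4-methoxybenzaldehyde | O=Cc1cc(OCc2ccccc2)c(OC)c(OCc2ccccc2)c1 | intermediate
5 | 3,5-bis(benzyloxy)-4-methoxyphenyl formate | O=COc1cc(OCc2ccccc2)c(OC)c(OCc2ccccc2)c1 | intermediate
6 | 3,5-bis(benzyloxy)-4-methoxyphenol | Oc1cc(OCc2ccccc2)c(OC)c(OCc2ccccc2)c1 | intermediate
7 | 3,5-bis(benzyloxy)-2-bromo-4-methoxyphenol | Oc1cc(OCc2ccccc2)c(OC)c(OCc2ccccc2)c1Br | intermediate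
8 | [3,5-bis(benzyloxy)-2-bromo-4-methoxyphenoxy]trimethylsilane | C[Si](C)(C)Oc1cc(OCc2ccccc2)c(OC)c(OCc2ccccc2)c1Br | intermediate
9 | lithium 3,5-bis(benzyloxy)-4-methoxy-2-(trimethylsilyl)phenoxide | [Li+].[O-]c1cc(OCc2ccccc2)c(OC)c(OCc2ccccc2)c1[Si](C)(C)C | intermediate
10 | 3,5-bis(benzyloxy)-4-methoxy-2-(trimethylsilyl)phenyl trifluoromethanesulfonate | C[Si](C)(C)c1c(OS(=O)(=O)C(F)(F)F)cc(OCc2ccccc2)c(OC)c1OCc1ccccc1 | intermediate
11 | 2,4,5-trimethoxybenzaldehyde | COc1cc(OC)c(C=O)cc1OC | starting material
12 | methyl methoxyacetate | COCC(=O)OC | starting material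
13 | methyl (Z)-2-methoxy-3-(2,4,5-trimethoxyphenyl)acrylate | COC(=O)/C(OC)=C/c1cc(OC)c(OC)cc1OC | intermediate
14 | (Z)-2-methoxy-3-(2,4,5-trimethoxyphenyl)acrylic acid | OC(=O)/C(OC)=C/c1cc(OC)c(OC)cc1OC | intermediate
15 | 3,5-bis(benzyloxy)-4-methoxybenzyne (1,2-didehydrobenzene, benzyloxy on the carbon next to one aryne carbon) | COC1=C(OCc2ccccc2)C#CC=C1OCc1ccccc1 | intermediate
16 | (Z)-1-[2,4-bis(benzyloxy)-6-hydroxy-3-methoxyphenyl]-2-methoxy-3-(2,4,5-trimethoxyphenyl)prop-2-en-1-one | COc1cc(OC)c(/C=C(\OC)C(=O)c2c(O)cc(OCc3ccccc3)c(OC)c2OCc2ccccc2)cc1OC | intermediate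
17 | 5,7-bis(benzyloxy)-3,6-dimethoxy-2-(2,4,5-trimethoxyphenyl)-4H-chromen-4-one | COc1cc(OC)c(-c2oc3cc(OCc4ccccc4)c(OC)c(OCc4ccccc4)c3c(=O)c2OC)cc1OC | intermediate
18 | 5,7-dihydroxy-3,6-dimethoxy-2-(2,4,5-trimethoxyphenyl)-4H-chromen-4-one | COc1cc(OC)c(-c2oc3cc(O)c(OC)c(O)c3c(=O)c2OC)cc1OC | intermediate
19 | 8-bromo-5,7-dihydroxy-3,6-dimethoxy-2-(2,4,5-trimethoxyphenyl)-4H-chromen-4-one | COc1cc(OC)c(-c2oc3c(Br)c(O)c(OC)c(O)c3c(=O)c2OC)cc1OC | intermediate
20 | 5,7-dihydroxy-3,6,8-trimethoxy-2-(2,4,5-trimethoxyphenyl)-4H-chromen-4-one (5,7-dihydroxy-3,6,8,2',4',5'-hexamethoxyflavone) | COc1cc(OC)c(-c2oc3c(OC)c(O)c(OC)c(O)c3c(=O)c2OC)cc1OC | target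

**Step count and risk**

Total step count: 12 (steps 1–6 to the aryne precursor, step 7 to the acid, step 8 the key step, steps 9–12 the endgame).
Longest linear sequence: 11 steps (from 1 to 20 through steps 1–6 and 8–12).

Steps most likely to fail:

1. Step 8 (aryne insertion). The aryl anion may be protonated before it transfers the acyl group, giving O-arylation only; the carboxylate may add with eroded regioselectivity; or the product phenoxide may be arylated by a second aryne. The fallback sets out from 7 and 14 and uses the known halogen–metal-exchange-triggered anionic Fries-type acyl shift. Esterification with EDC·HCl and DMAP in CH2Cl2 should give 3,5-bis(benzyloxy)-2-bromo-4-methoxyphenyl (Z)-2-methoxy-3-(2,4,5-trimethoxyphenyl)prop-2-enoate F1. Bromine–lithium exchange with n-BuLi in THF at −95 °C should then place the aryllithium between the ester oxygen and the benzyloxy group, so that the acyl group migrates from oxygen to that carbon through the same four-membered alkoxide, now with the position fixed by the bromine. Aqueous work-up returns the route at 16.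

2. Step 12 (copper-catalysed methoxylation). Reductive loss of bromine or base-induced opening of the chromone ring may compete on the unprotected polyphenol at high temperature. The fallback sets out from 19 and protects before a palladium-catalysed C–O coupling. Benzylation (BnBr, K2CO3, DMF, 80 °C) should give 5,7-bis(benzyloxy)-8-bromo-3,6-dimethoxy-2-(2,4,5-trimethoxyphenyl)-4H-chromen-4-one F2. Coupling with methanol (Pd2(dba)3, tBuBrettPhos, Cs2CO3, MeOH, toluene, 80 °C) should give 5,7-bis(benzyloxy)-3,6,8-trimethoxy-2-(2,4,5-trimethoxyphenyl)-4H-chromen-4-one F3. Hydrogenolysis (H2, 10% Pd/C, EtOAc–MeOH, rt) comes back to the route at 20.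

3. Step 9 (iodine/DMSO cyclisation). Nuclear iodination of the electron-rich rings, loss of benzyl groups to HI at high temperature, or slow ring closure because the α-methoxy group lowers the electrophilicity of the β-carbon may intervene. The fallback sets out from 16 and separates ring closure from oxidation. Base-mediated oxa-Michael isomerisation (NaOAc, EtOH, reflux) should give trans-5,7-bis(benzyloxy)-3,6-dimethoxy-2-(2,4,5-trimethoxyphenyl)chroman-4-one F4 (racemic; the cis isomer would converge). Dehydrogenation with DDQ in dioxane at reflux removes both stereocentres and comes back to the route at 17.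

**Further compounds**

F1 | step 8 | 3,5-bis(benzyloxy)-2-bromo-4-methoxyphenyl (Z)-2-methoxy-3-(2,4,5-trimethoxyphenyl)prop-2-enoate | COc1cc(OC)c(/C=C(\OC)C(=O)Oc2cc(OCc3ccccc3)c(OC)c(OCc3ccccc3)c2Br)cc1OC
F2 | step 12 | 5,7-bis(benzyloxy)-8-bromo-3,6-dimethoxy-2-(2,4,5-trimethoxyphenyl)-4H-chromen-4-one | COc1cc(OC)c(-c2oc3c(Br)c(OCc4ccccc4)c(OC)c(OCc4ccccc4)c3c(=O)c2OC)cc1OC
F3 | step 12 | 5,7-bis(benzyloxy)-3,6,8-trimethoxy-2-(2,4,5-trimethoxyphenyl)-4H-chromen-4-one | COc1cc(OC)c(-c2oc3c(OC)c(OCc4ccccc4)c(OC)c(OCc4ccccc4)c3c(=O)c2OC)cc1OC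
F4 | step 9 | trans-5,7-bis(benzyloxy)-3,6-dimethoxy-2-(2,4,5-trimethoxyphenyl)chroman-4-one (racemic, (2S,3S) enantiomer drawn) | CO[C@@H]1C(=O)c2c(OCc3ccccc3)c(OC)c(OCc3ccccc3)cc2O[C@H]1c1cc(OC)c(OC)cc1OC
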